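The flavanone is disconnected at C2–C1′ into a 5-hydroxy-6-prenyl-7-silyloxychromone and an arylboronic acid that already carries the (R)-epoxide; a rhodium-catalysed enantioselective 1,4-arylation joins them and sets C2. The pyranone ring (O1, C2, C3, C4, C4a, C8a) is not closed by cyclisation but grown from the furanone ring of commercial 4,6-dihydroxybenzofuran-3(2H)-one. The feature exploited is the C3 methylene lying between the C4 carbonyl and the oxygen-bearing C2: it is added as a cyclopropane CH2 across the furanone enol silyl ether, and iron(III) oxidation then cleaves the shared bond, releasing strain and enlarging the five-membered ring to the chromone in one operation.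

Key step: step 4

Assumption (chemistry): the (S)-configured biaryl bisphosphine is taken to deliver the aryl group to the same enone face as in the 2-cyclohexenone model (which gives (S)-3-arylcyclohexanones and corresponds to 2S here); if the sense proves opposite, the antipodal ligand is used.

Step 1
Reactants: 1 4,6-dihydroxybenzofuran-3(2H)-one
Product: 2 4-hydroxy-6-(triisopropylsilyloxy)benzofuran-3(2H)-one
Conditions: TIPSCl (1.05 equiv), imidazole, DMF, 0 °C
Reagents that add atoms: triisopropylsilyl chloride, CC(C)[Si](Cl)(C(C)C)C(C)C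
Why: Selective phenol silylation; the 6-OH (para to the ketone, more acidic, unhindered) should react ahead of the 4-OH, which is hydrogen-bonded to the C3 carbonyl.

Step 2
Reactants: 2 4-hydroxy-6-(triisopropylsilyloxy)benzofuran-3(2H)-one
Product: 3 6-(triisopropylsilyloxy)-3,4-bis(trimethylsilyloxy)benzofuran
Conditions: TMSOTf (2.4 equiv), Et3N, CH2Cl2, 0 °C; non-aqueous work-up (pentane), used directly
Reagents that add atoms: trimethylsilyl trifluoromethanesulfonate, C[Si](C)(C)OS(=O)(=O)C(F)(F)F
Why: Soft enolisation and O-silylation; enol silyl ether formation is favoured by aromatisation to the benzofuran, and the 4-OH is capped in the same operation.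

Step 3
Reactants: 3 6-(triisopropylsilyloxy)-3,4-bis(trimethylsilyloxy)benzofuran
Product: 4 cis-fused, racemic 4-(triisopropylsilyloxy)-6,6b-bis(trimethylsilyloxy)-1a,6b-dihydro-1H-cyclopropa[b]benzofuran
Conditions: Et2Zn (2 equiv), CH2I2 (4 equiv), CH2Cl2, 0 °C to rt; pyridine quench
Reagents that add atoms: diiodomethane, ICI
Why: Simmons–Smith (Furukawa) cyclopropanation of the C2=C3 enol ether bond, which carries two oxygen donors and should be the most nucleophilic alkene present; the two new centres are cis by ring fusion, racemic, and erased in step 4.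

Step 4
Reactants: 4 cis-fused, racemic 4-(triisopropylsilyloxy)-6,6b-bis(trimethylsilyloxy)-1a,6b-dihydro-1H-cyclopropa[b]benzofuran
Product: 6 5-hydroxy-7-(triisopropylsilyloxy)-4H-chromen-4-one, via 2-chlorochroman-4-one 5 (not isolated)
Conditions: FeCl3 (2.2 equiv), DMF, 0 °C to rt; then Et3N; aq. NH4Cl work-up
Reagents that add atoms: iron(III) chloride, Cl[Fe](Cl)Cl (supplies the chlorine of intermediate 5; no atom of it remains in 6)
Why: Iron(III) oxidises the silyloxycyclopropane by single-electron transfer (the enol Me3Si group leaves as Me3SiCl) to a cyclopropyloxy radical, which undergoes β-scission of the internal C1a–C6b bond: strain is released, the aryl ketone C4=O forms and the radical lands on C2, where the ring oxygen stabilises it; chlorine transfer from FeCl3 gives the α-chloro ether 5, and Et3N removes HCl to give the chromone. The closest known reaction type is the Ito–Saegusa FeCl3 ring enlargement of 1-silyloxybicyclo[n.1.0]alkanes to 2-cycloalkenones. No ring is closed by bond formation: the six-membered pyranone arises from the five-membered furan ring by cleavage of the zero-atom bridge of the oxabicyclo[3.1.0]hexane, a one-carbon enlargement that places the new CH2 as C3 between C4 and C2. No stereocentre is formed, and both racemic cyclopropane centres disappear. The selectivity needed is internal over external (C6b–C1) bond cleavage; it should be secured by the oxygen-stabilised secondary radical (against a primary one) and by the better overlap of the fused bond with the oxygen-centred radical. Aqueous work-up also frees the chelated 5-OH from its trimethylsilyl ether, which step 5 requires.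

Step 5
Reactants: 6 5-hydroxy-7-(triisopropylsilyloxy)-4H-chromen-4-one
Product: 7 5-hydroxy-6-iodo-7-(triisopropylsilyloxy)-4H-chromen-4-one
Conditions: BnMe3N·ICl2 (1.05 equiv), CaCO3, CH2Cl2/MeOH, rt
Reagents that add atoms: benzyltrimethylammonium dichloroiodate, C[N+](C)(C)Cc1ccccc1.Cl[I-]Cl
Why: Electrophilic aromatic iodination; 5-hydroxy-7-alkoxy chromones and flavones are expected to react at C6, ortho to the chelated 5-OH, and not at C8.

Step 6
Reactants: 7 5-hydroxy-6-iodo-7-(triisopropylsilyloxy)-4H-chromen-4-one; 8 tributyl(3-methylbut-2-en-1-yl)stannane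
Product: 9 5-hydroxy-6-(3-methylbut-2-en-1-yl)-7-(triisopropylsilyloxy)-4H-chromen-4-one
Conditions: Pd(PPh3)4 (5 mol%), DMF, 90 °C
Reagents that add atoms: none
Why: Stille coupling under neutral conditions that the silyl ether and the free 5-OH should tolerate; reductive elimination at the less hindered allyl terminus should give the linear prenyl group.

Step 7
Reactants: 10 4-bromophenol; 11 1-bromo-3-methylbut-2-ene
Product: 12 4-bromo-2-(3-methylbut-2-en-1-yl)phenol
Conditions: NaH, toluene, 0 °C to rt
Reagents that add atoms: none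
Why: ortho-C-alkylation of a sodium phenoxide in a non-polar solvent, where the tight ion pair directs the allylic halide to the ring carbon next to oxygen; the para position is blocked by bromine.

Step 8
Reactants: 12 4-bromo-2-(3-methylbut-2-en-1-yl)phenol
Product: 13 [4-bromo-2-(3-methylbut-2-en-1-yl)phenoxy]triisopropylsilane
Conditions: TIPSCl, imidazole, DMF, rt
Reagents that add atoms: triisopropylsilyl chloride, CC(C)[Si](Cl)(C(C)C)C(C)C
Why: Standard silyl ether formation; it removes the phenol that would otherwise open the epoxide made in step 9.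

Step 9
Reactants: 13 [4-bromo-2-(3-methylbut-2-en-1-yl)phenoxy]triisopropylsilane
Product: 14 {4-bromo-2-[((2R)-3,3-dimethyloxiran-2-yl)methyl]phenoxy}triisopropylsilane
Conditions: D-fructose-derived Shi ketone (30 mol%), Oxone, K2CO3, Bu4NHSO4, MeCN/dimethoxymethane–aq. borate/EDTA buffer (pH about 10.5), 0 °C
Reagents that add atoms: potassium peroxymonosulfate (Oxone), [K+].[O-]S(=O)(=O)OO
Why: Shi asymmetric epoxidation of a trisubstituted alkene; the dioxirane of the D-fructose-derived ketone should attack through the spiro transition state and give the (R)-epoxide under catalyst control.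

Step 10
Reactants: 14 {4-bromo-2-[((2R)-3,3-dimethyloxiran-2-yl)methyl]phenoxy}triisopropylsilane
Product: 16 {3-[((2R)-3,3-dimethyloxiran-2-yl)methyl]-4-(triisopropylsilyloxy)phenyl}boronic acid, via aryllithium 15 (not isolated)
Conditions: B(OiPr)3 (1.5 equiv) present, n-BuLi (1.05 equiv) added, THF/toluene, −78 °C; aq. NH4Cl
Reagents that add atoms: triisopropyl borate, CC(C)OB(OC(C)C)OC(C)C; water, O (hydroxyl oxygens on hydrolysis); n-butyllithium, [Li]CCCC (lithium of 15 only)
Why: Bromine–lithium exchange with in situ borate trapping; exchange at −78 °C should be much faster than attack of an organolithium on the hindered trisubstituted epoxide, which is not touched at its stereocentre.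

Step 11
Reactants: 9 5-hydroxy-6-(3-methylbut-2-en-1-yl)-7-(triisopropylsilyloxy)-4H-chromen-4-one; 16 {3-[((2R)-3,3-dimethyloxiran-2-yl)methyl]-4-(triisopropylsilyloxy)phenyl}boronic acid (2 equiv)
Product: 17 (2S)-2-{3-[((2R)-3,3-dimethyloxiran-2-yl)methyl]-4-(triisopropylsilyloxy)phenyl}-5-hydroxy-6-(3-methylbut-2-en-1-yl)-7-(triisopropylsilyloxy)chroman-4-one
Conditions: [Rh(OH)(cod)]2 (2.5 mol%), (S)-MeO-F12-BIPHEP (5.5 mol%), toluene/H2O, 40 °C, no added base
Reagents that add atoms: none
Why: Hayashi–Miyaura rhodium-catalysed asymmetric 1,4-addition of an arylboronic acid to a chromone; the aryl–rhodium species adds to C2 on the enone face chosen by the ligand (catalyst control, the epoxide centre being remote) to give 2S, and the base-free medium should spare the epoxide, the silyl ethers and the flavanone from retro-oxa-Michael racemisation.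

Step 12
Reactants: 17 (2S)-2-{3-[((2R)-3,3-dimethyloxiran-2-yl)methyl]-4-(triisopropylsilyloxy)phenyl}-5-hydroxy-6-(3-methylbut-2-en-1-yl)-7-(triisopropylsilyloxy)chroman-4-one
Product: 18 (2S)-2-{3-[((2R)-3,3-dimethyloxiran-2-yl)methyl]-4-hydroxyphenyl}-5,7-dihydroxy-6-(3-methylbut-2-en-1-yl)chroman-4-one
Conditions: TBAF (2.2 equiv), AcOH (2.5 equiv), THF, 0 °C
Reagents that add atoms: none
Why: Fluoride cleavage of both aryl silyl ethers; the acetic acid buffer keeps the phenols protonated, so that neither opening of the neighbouring epoxide by the 4′-phenoxide nor base-induced ring opening of the flavanone (loss of C2 configuration) should occur.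

Compound list
1 | 4,6-dihydroxybenzofuran-3(2H)-one | O=C1COc2cc(O)cc(O)c12 | starting material
2 | 4-hydroxy-6-(triisopropylsilyloxy)benzofuran-3(2H)-one | O=C1COc2cc(O[Si](C(C)C)(C(C)C)C(C)C)cc(O)c12 | intermediate
3 | 6-(triisopropylsilyloxy)-3,4-bis(trimethylsilyloxy)benzofuran | C[Si](C)(C)Oc1coc2cc(O[Si](C(C)C)(C(C)C)C(C)C)cc(O[Si](C)(C)C)c12 | intermediate
4 | cis-fused, racemic 4-(triisopropylsilyloxy)-6,6b-bis(trimethylsilyloxy)-1a,6b-dihydro-1H-cyclopropa[b]benzofuran | C[Si](C)(C)OC12CC1Oc1cc(O[Si](C(C)C)(C(C)C)C(C)C)cc(O[Si](C)(C)C)c12 | intermediate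
5 | 2-chloro-7-(triisopropylsilyloxy)-5-(trimethylsilyloxy)chroman-4-one (racemic) | O=C1CC(Cl)Oc2cc(O[Si](C(C)C)(C(C)C)C(C)C)cc(O[Si](C)(C)C)c12 | intermediate (not isolated)
6 | 5-hydroxy-7-(triisopropylsilyloxy)-4H-chromen-4-one | O=c1ccoc2cc(O[Si](C(C)C)(C(C)C)C(C)C)cc(O)c12 | intermediate
7 | 5-hydroxy-6-iodo-7-(triisopropylsilyloxy)-4H-chromen-4-one | O=c1ccoc2cc(O[Si](C(C)C)(C(C)C)C(C)C)c(I)c(O)c12 | intermediate
8 | tributyl(3-methylbut-2-en-1-yl)stannane | CCCC[Sn](CCCC)(CCCC)CC=C(C)C | starting material
9 | 5-hydroxy-6-(3-methylbut-2-en-1-yl)-7-(triisopropylsilyloxy)-4H-chromen-4-one | CC(C)=CCc1c(O[Si](C(C)C)(C(C)C)C(C)C)cc2occc(=O)c2c1O | intermediate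
10 | 4-bromophenol | Oc1ccc(Br)cc1 | starting material
11 | 1-bromo-3-methylbut-2-ene (prenyl bromide) | CC(C)=CCBr | starting material
12 | 4-bromo-2-(3-methylbut-2-en-1-yl)phenol | CC(C)=CCc1cc(Br)ccc1O | intermediate
13 | [4-bromo-2-(3-methylbut-2-en-1-yl)phenoxy]triisopropylsilane | CC(C)=CCc1cc(Br)ccc1O[Si](C(C)C)(C(C)C)C(C)C | intermediate
14 | {4-bromo-2-[((2R)-3,3-dimethyloxiran-2-yl)methyl]phenoxy}triisopropylsilane | Brc1ccc(O[Si](C(C)C)(C(C)C)C(C)C)c(C[C@H]2OC2(C)C)c1 | intermediate
15 | {3-[((2R)-3,3-dimethyloxiran-2-yl)methyl]-4-(triisopropylsilyloxy)phenyl}lithium | [Li]c1ccc(O[Si](C(C)C)(C(C)C)C(C)C)c(C[C@H]2OC2(C)C)c1 | intermediate (not isolated)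
16 | {3-[((2R)-3,3-dimethyloxiran-2-yl)methyl]-4-(triisopropylsilyloxy)phenyl}boronic acid | OB(O)c1ccc(O[Si](C(C)C)(C(C)C)C(C)C)c(C[C@H]2OC2(C)C)c1 | intermediate
17 | (2S)-2-{3-[((2R)-3,3-dimethyloxiran-2-yl)methyl]-4-(triisopropylsilyloxy)phenyl}-5-hydroxy-6-(3-methylbut-2-en-1-yl)-7-(triisopropylsilyloxy)chroman-4-one | CC(C)=CCc1c(O[Si](C(C)C)(C(C)C)C(C)C)cc2c(c1O)C(=O)C[C@@H](c1ccc(O[Si](C(C)C)(C(C)C)C(C)C)c(C[C@H]3OC3(C)C)c1)O2 | intermediate
18 | (2S)-2-{3-[((2R)-3,3-dimethyloxiran-2-yl)methyl]-4-hydroxyphenyl}-5,7-dihydroxy-6-(3-methylbut-2-en-1-yl)chroman-4-one | CC(C)=CCc1c(O)cc2c(c1O)C(=O)C[C@@H](c1ccc(O)c(C[C@H]3OC3(C)C)c1)O2 | target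

Total step count: 12. Longest linear sequence: 8 (steps 1–6, 11, 12); the boronic acid branch (steps 7–10) has 4 steps.

Steps most likely to fail

Step 11. The aryl transfer to the electron-rich, 5-hydroxylated chromone may be slow or poorly face-selective, and protodeboronation of the boronic acid may outrun it. Fallback: from 9 and 16 the addition is run with achiral [Rh(OH)(cod)]2 alone, which should give the C2-epimeric mixture of silylated flavanones F5 without facial control. Because the (R)-epoxide makes the two C2 epimers diastereomers, they are separated by preparative HPLC on a chiral stationary phase. The (2R)-epimer is re-equilibrated with catalytic DBU in toluene through the ring-opened 2′,6′-dihydroxychalcone F6 (not isolated) and recycled; the (2S)-epimer is 17, where the route is rejoined.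

Step 4. Iron(III) may over-oxidise the electron-rich arene, or the external cyclopropane bond may break and give the 2-methylfuranone instead of the enlarged ring. Fallback: from 3 (bypassing 4), dibromocarbene (CHBr3, KOtBu, pentane, −30 °C to rt) adds to the same enol ether bond to give the cis-fused 1,1-dibromo-4-(triisopropylsilyloxy)-6,6b-bis(trimethylsilyloxy)-1a,6b-dihydro-1H-cyclopropa[b]benzofuran F1. It is not isolated: silyloxy-assisted disrotatory opening with loss of bromide enlarges the ring directly to 3-bromo-5-hydroxy-7-(triisopropylsilyloxy)-4H-chromen-4-one F2 (dihalocarbene ring enlargement of silyl enol ethers to 2-halo-enones). Zinc dust in AcOH/THF removes the bromine and returns to 6.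

Step 5. Iodination may lose regiocontrol, with attack at C8 or at both C6 and C8. Fallback: from 6, Mitsunobu O-allylation of the 5-OH (allyl alcohol, PPh3, DIAD, THF) gives 5-(allyloxy)-7-(triisopropylsilyloxy)-4H-chromen-4-one F3. Aromatic Claisen rearrangement (Eu(fod)3 cat., CHCl3, 60 °C, or thermal) can deliver the allyl group only to C6 and gives 6-allyl-5-hydroxy-7-(triisopropylsilyloxy)-4H-chromen-4-one F4. Cross-metathesis with 2-methyl-2-butene (Grubbs second-generation catalyst, CH2Cl2, 40 °C) converts allyl into prenyl and returns to 9.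

Further compounds
F1 | step 4 | cis-fused, racemic 1,1-dibromo-4-(triisopropylsilyloxy)-6,6b-bis(trimethylsilyloxy)-1a,6b-dihydro-1H-cyclopropa[b]benzofuran | C[Si](C)(C)OC12C(Br)(Br)C1Oc1cc(O[Si](C(C)C)(C(C)C)C(C)C)cc(O[Si](C)(C)C)c12
F2 | step 4 | 3-bromo-5-hydroxy-7-(triisopropylsilyloxy)-4H-chromen-4-one | O=c1c(Br)coc2cc(O[Si](C(C)C)(C(C)C)C(C)C)cc(O)c12
F3 | step 5 | 5-(allyloxy)-7-(triisopropylsilyloxy)-4H-chromen-4-one | C=CCOc1cc(O[Si](C(C)C)(C(C)C)C(C)C)cc2occc(=O)c12
F4 | step 5 | 6-allyl-5-hydroxy-7-(triisopropylsilyloxy)-4H-chromen-4-one | C=CCc1c(O[Si](C(C)C)(C(C)C)C(C)C)cc2occc(=O)c2c1O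
F5 | step 11 | C2-epimeric mixture of 2-{3-[((2R)-3,3-dimethyloxiran-2-yl)methyl]-4-(triisopropylsilyloxy)phenyl}-5-hydroxy-6-(3-methylbut-2-en-1-yl)-7-(triisopropylsilyloxy)chroman-4-one | CC(C)=CCc1c(O[Si](C(C)C)(C(C)C)C(C)C)cc2c(c1O)C(=O)CC(c1ccc(O[Si](C(C)C)(C(C)C)C(C)C)c(C[C@H]3OC3(C)C)c1)O2
F6 | step 11 | (E)-1-[2,6-dihydroxy-3-(3-methylbut-2-en-1-yl)-4-(triisopropylsilyloxy)phenyl]-3-{3-[((2R)-3,3-dimethyloxiran-2-yl)methyl]-4-(triisopropylsilyloxy)phenyl}prop-2-en-1-one | CC(C)=CCc1c(O[Si](C(C)C)(C(C)C)C(C)C)cc(O)c(C(=O)/C=C/c2ccc(O[Si](C(C)C)(C(C)C)C(C)C)c(C[C@H]3OC3(C)C)c2)c1O
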